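All runs stem from a simulated flask on assumed constants; the scatter is artificial.

Decide first which charge, if any, is to be held back in the next flask, and count the decision in half-lives of substrate.

| flask | substrate | partner | second reagent | third reagent | remark | time |
|---|---|---|---|---|---|---|
| maple | 2.0 × 10⁻⁴ M | 0.80 mM | 0.22 mM | 0.14 mM | run made earlier |  |
| elm | 2.0 × 10⁻⁴ M | 0.80 mM | 0.22 mM | 0.094 mM | run made earlier |  |
| oak | 2.0 × 10⁻⁴ M | 0.80 mM | 0.22 mM | 0.21 mM | run made earlier |  |
| Friday's | 2.0 × 10⁻⁴ M | 0.800 mM | 0.220 mM | 0.140 mM | everything together at the start | 12 min |
| Saturday's | 2.0 × 10⁻⁴ M | 0.800 mM (in portions, 5, over 5.0 min) | 0.220 mM | 0.140 mM | first portion at the start, last at 5.0 min | 12 min |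
| Monday's | 2.0 × 10⁻⁴ M (fed, over 5.0 min) | 0.800 mM | 0.220 mM | 0.140 mM | all else is in the flask from the start; the feed brings no volume worth counting | 12 min |
| Sunday's | 2.0 × 10⁻⁴ M | 0.800 mM (fed, over 5.0 min) | 0.220 mM | 0.140 mM | all else is in the flask from the start; the feed brings no volume worth counting | 12 min |

- maple (time / min: target / %, substrate / %): 1.33: 2.8, 29.1; 3.00: 8.4, 9.5; 4.00: 12.2, 4.8; 6.00: 18.6, 1.4; 8.00: 24.3, 0.3
- elm (time / min: target / %, substrate / %): 3.00: 5.7, 9.2; 6.00: 12.6, 1.5; 8.00: 17.0, 0.3; 12.0: 23.4, 0.3; 15.0: 26.8, 0
- oak (time / min: target / %, substrate / %): 3.00: 12.3, 9.2; 6.00: 25.4, 1.0; 8.00: 32.1, 0.2; 12.0: 41.4, 0; 15.0: 45.8, 0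

(each reading ± 0.3 percentage points)

- percentages count the substrate that a species holds: one side product B counts as two
- candidate steps: substrate + partner -> intermediate A; substrate + target -> side product B; substrate + second reagent -> side product A; partner <-> dormant form; third reagent + intermediate B -> target; second reagent + intermediate A -> intermediate B

1. which flask leads in amount of target, in percent of the substrate charged ("all alike" within 1.5 percentage points) (Friday's / Saturday's / Monday's / Sunday's / all alike)
2. how much target is there at the end, in percent of the substrate charged: Friday's
3. how much target is there at the end, in percent of the substrate charged: Saturday's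
4. how much target is there at the end, in percent of the substrate charged: Monday's
5. how much target is there at the end, in percent of the substrate charged: Sunday's

Among the candidate steps, substrate goes with partner towards intermediate A, and on towards target, with second reagent to side product A, or with target to side product B. At 3.00 min the reading of substrate is 9.2% in the elm run and 9.2% in the oak run, although third reagent differs by a factor of 2.23. Target in the same readings differs by a factor of 2.16. So between these two runs the reading of substrate does not follow third reagent while target does, which points to a slow last step with third reagent, the rate-limiting step.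

In the maple run the reading of substrate falls from 29.1% of its charge at 1.33 min to 9.5% at 3.00 min; taken as a pseudo-first-order decay, that stretch gives a half-life as a reading:

half-life = 1.67 min / 1.62 halvings = 1.03 min

This half-life of substrate read in the maple run serves as the clock for the additions asked about:

midpoint of the addition = 2.50 min = 2.43 half-lives

whole addition = 5.0 min = 4.85 half-lives

Partner held back, as in Saturday's and Sunday's flasks, arrives on average later than one half-life, so until then second reagent meets the substrate with less partner beside it, and side product A is expected to gain. Substrate held back, as in Monday's flask, enters over 4.85 half-lives, so each part is expected to be used soon after it enters, and the cost is lateness. With target rising in the maple run from 18.6% to 24.3% over 2.00 min, that lateness is estimated to cost, over the midpoint of the addition: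

7.1 percentage points of target

The decision is therefore to hold nothing back, as in Friday's flask.

The forecast names Friday's, with 32% there, 23% in Saturday's, 27% in Monday's and 20% in Sunday's, on the ground that “Slow partner addition leaves substrate exposed to second reagent”; its gap between Friday's and Monday's, 5 points, is narrower than the reckoning here.

The flasks give 31.7% in Friday's, 19.6% in Saturday's, 25.3% in Monday's and 18.0% in Sunday's, so Friday's leads, with Monday's 6.4 points behind.

    substrate + partner → intermediate A (k = 16.9 /M/s)
    substrate + target → side product B (k = 36.1 /M/s)
    substrate + second reagent → side product A (k = 41.3 /M/s)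
    partner ⇌ dormant form (K = 0.360, k = 0.0238 /s)
    third reagent + intermediate B → target (k = 11.6 /M/s)
    second reagent + intermediate A → intermediate B (k = 779 /M/s)

In Sunday's flask half of the loss of substrate to side product A up to 12 min is done by 0.799 min, inside one maple half-life of 1.03 min, while half of the making of intermediate A is done only by 2.78 min, or 2.70 such half-lives. In Monday's flask, whose feed spans 4.85 of them, side product A stands at 33.4% at 12.0 min, against 60.4% in Sunday's flask.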